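Ring A is a 3-bromocatechol whose neighbouring carbons C1 and C6 carry the sulfooxyethyl chain and the benzylic bridge. It is cut into a four-carbon diene (C2–C5, carrying O3, O4 and Br5) and a two-carbon alkyne (C1, C6). Thermal Diels-Alder addition of 1-bromo-2,3-bis(silyloxy)cyclohexa-1,3-diene 13 to the ring B aryl ynone 8, then loss of ethene, forms C1–C2 and C5–C6 and aromatises ring A in one operation, with bromine locked at C5. All phenols travel as tert-butyldimethylsilyl ethers (ring B is demethylated at the aldehyde stage), so the chain alcohol alone is sulfated and fluoride frees the catechols last.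

Key step: step 9

Assumption (chemistry): the target is taken as the free hydrogen sulfate as drawn; 1 and 5 are bought; TBS = tert-butyldimethylsilyl and TBSO = (tert-butyldimethylsilyl)oxy; 7, 14 and 16 are racemic and lose their stereocentres before the achiral target.

Step 1
Reactants: 1 5-bromovanillin (3-bromo-4-hydroxy-5-methoxybenzaldehyde)
Product: 2 2,3-dibromo-4-hydroxy-5-methoxybenzaldehyde (5,6-dibromovanillin)
Conditions: Br2 (1.2 equiv), Fe powder (cat.), AcOH, rt
Reagents that add atoms: bromine, BrBr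
Why: Electrophilic aromatic bromination, in which attack para to the methoxy group should be favoured over the crowded position between the formyl and methoxy groups.

Step 2
Reactants: 2 2,3-dibromo-4-hydroxy-5-methoxybenzaldehyde
Product: 3 2,3-dibromo-4,5-dihydroxybenzaldehyde
Conditions: BBr3 (3 equiv), CH2Cl2, −78 °C to rt; H2O
Reagents that add atoms: none
Why: BBr3 cleavage of the aryl methyl ether (aryloxyborane formation, bromide attack on methyl) is carried out on a simple aldehyde so that no harsh demethylation is needed once the sulfate or the silyl ethers are present.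

Step 3
Reactants: 3 2,3-dibromo-4,5-dihydroxybenzaldehyde
Product: 4 2,3-dibromo-4,5-bis(TBSO)benzaldehyde
Conditions: TBSCl (3 equiv), imidazole, DMAP (cat.), DMF, rt to 40 °C
Reagents that add atoms: tert-butyldimethylsilyl chloride, CC(C)(C)[Si](C)(C)Cl
Why: Imidazole-promoted O-silylation of both phenols (silyl ether formation) gives a catechol protection that tolerates acetylide addition, heat and acid and is later removed by fluoride.

Step 4
Reactants: 5 tert-butyl(but-3-yn-1-yloxy)dimethylsilane; 4 2,3-dibromo-4,5-bis(TBSO)benzaldehyde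
Product: 7 1-[2,3-dibromo-4,5-bis(TBSO)phenyl]-5-(TBSO)pent-2-yn-1-ol (racemic), via lithium acetylide 6 (not isolated)
Conditions: 5 (1.2 equiv), n-BuLi (1.1 equiv), THF, −78 °C; then 4, −78 to −40 °C; aq. NH4Cl
Reagents that add atoms: none
Why: 1,2-Addition of a lithium acetylide to an aryl aldehyde, with the alkyne in excess over n-BuLi so that no alkyllithium remains to exchange the aryl bromides; the carbinol centre forms as a racemate and is oxidised away in step 5.

Step 5
Reactants: 7 1-[2,3-dibromo-4,5-bis(TBSO)phenyl]-5-(TBSO)pent-2-yn-1-ol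
Product: 8 1-[2,3-dibromo-4,5-bis(TBSO)phenyl]-5-(TBSO)pent-2-yn-1-one
Conditions: activated MnO2 (15 equiv), CH2Cl2, rt
Reagents that add atoms: none
Why: MnO2 oxidation of a benzylic, propargylic alcohol is selective and neutral, so the silyl ethers and the sensitive ynone should survive.

Step 6
Reactants: 9 cyclohexane-1,2-dione
Product: 10 3-bromo-2-hydroxycyclohex-2-en-1-one (enol form of 3-bromocyclohexane-1,2-dione)
Conditions: NBS (1.0 equiv), CH2Cl2, 0 °C to rt
Reagents that add atoms: N-bromosuccinimide, O=C1CCC(=O)N1Br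
Why: Electrophilic α-bromination of the dione through its 2-hydroxy-enone tautomer, whose enol carbon C3 attacks NBS, followed by re-enolisation toward the bromine-bearing carbon to the stable bromo diosphenol.

Step 7
Reactants: 10 3-bromo-2-hydroxycyclohex-2-en-1-one
Product: 11 3-bromo-2-(TBSO)cyclohex-2-en-1-one
Conditions: TBSCl (1.2 equiv), imidazole, CH2Cl2, 0 °C to rt
Reagents that add atoms: tert-butyldimethylsilyl chloride, CC(C)(C)[Si](C)(C)Cl
Why: O-Silylation of the acidic diosphenol hydroxyl (silyl enol ether formation) fixes the first enol ether with bromine on its β-carbon.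

Step 8
Reactants: 11 3-bromo-2-(TBSO)cyclohex-2-en-1-one
Product: 13 1-bromo-2,3-bis(TBSO)cyclohexa-1,3-diene, via lithium dienolate 12 (not isolated)
Conditions: LiN(iPr)2 (1.1 equiv), THF, −78 °C; TBSCl, DMPU, −78 to 0 °C; pentane, filtration, Et3N-deactivated silica
Reagents that add atoms: tert-butyldimethylsilyl chloride, CC(C)(C)[Si](C)(C)Cl
Why: Kinetic α′-deprotonation of the enone by the hindered amide gives the cross-conjugated lithium dienolate and O-silylation gives the 2,3-bis(silyloxy)diene (silyl enol ether formation); the vinylic bromide is inert to the amide at −78 °C and the bulky silyl groups let the diene be isolated.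

Step 9
Reactants: 13 1-bromo-2,3-bis(TBSO)cyclohexa-1,3-diene; 8 1-[2,3-dibromo-4,5-bis(TBSO)phenyl]-5-(TBSO)pent-2-yn-1-one
Product: 15 [2-bromo-6-[2-(TBSO)ethyl]-3,4-bis(TBSO)phenyl][2,3-dibromo-4,5-bis(TBSO)phenyl]methanone, via bicyclo[2.2.2]octa-2,5-diene cycloadduct 14 (not isolated)
Conditions: 13 (2 equiv), BHT (cat.), mesitylene, Ar, 120 °C then 165 °C
Reagents that add atoms: none
Why: The electron-rich bis(silyloxy)diene 13 adds suprafacially to the electron-poor acetylenic ketone 8 in a concerted, asynchronous [4+2] cycloaddition that forms C1–C2 and C5–C6 and gives bicyclooctadiene 14, whose bridgehead bromide has no pathway for elimination. On stronger heating 14 loses its saturated two-carbon bridge as ethene in a retro-[4+2] reaction made irreversible by the aromatisation of ring A; this is the Alder–Rickert arene synthesis, established for 2-silyloxy- and 2,3-bis(silyloxy)cyclohexa-1,3-dienes with acetylenic ketones and esters. Ring A is thus closed by an intermolecular six-membered cycloaddition in which both ring bonds arise in one step, followed by cycloreversion. The two bridgehead stereocentres of 14 form as a racemate with the relative configuration dictated by the bicycle, and both vanish on aromatisation, so 15 has no stereocentre. The step needs ortho regioselectivity: the unsubstituted diene terminus carries the larger HOMO coefficient (bromine behaves as the terminal substituent of a 1-substituted diene) and pairs with the ynone β-carbon, which has the larger LUMO coefficient, so the brominated terminus bonds to the acyl-bearing α-carbon. Excess diene, a radical inhibitor and staged heating (addition first, extrusion second) are meant to keep diene 1,5-hydrogen shifts and ynone polymerisation from competing.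

Step 10
Reactants: 15 [2-bromo-6-[2-(TBSO)ethyl]-3,4-bis(TBSO)phenyl][2,3-dibromo-4,5-bis(TBSO)phenyl]methanone
Product: 16 [2-bromo-6-[2-(TBSO)ethyl]-3,4-bis(TBSO)phenyl][2,3-dibromo-4,5-bis(TBSO)phenyl]methanol (racemic)
Conditions: iBu2AlH (1.5 equiv), CH2Cl2, −78 to 0 °C; aq. KNaC4H4O6 (potassium sodium tartrate)
Reagents that add atoms: none
Why: Hydride reduction of the hindered diaryl ketone with a non-basic aluminium hydride spares the aryl silyl ethers para to the carbonyl and the aryl bromides; the carbinol centre forms as a racemate and is removed in step 11.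

Step 11
Reactants: 16 [2-bromo-6-[2-(TBSO)ethyl]-3,4-bis(TBSO)phenyl][2,3-dibromo-4,5-bis(TBSO)phenyl]methanol
Product: 18 2-[3-bromo-2-[2,3-dibromo-4,5-bis(TBSO)benzyl]-4,5-bis(TBSO)phenyl]ethanol, via penta-silylated diarylmethane 17 (not isolated)
Conditions: Et3SiH (5 equiv), CF3CO2H (10 equiv), CH2Cl2, −20 to 0 °C; then THF–H2O, rt; aq. NaHCO3
Reagents that add atoms: none
Why: Ionic hydrogenation: acid ionises the carbinol to a diarylmethyl cation stabilised by a para silyloxy group on each ring and Et3SiH delivers hydride, after which aqueous acid cleaves only the primary alkyl silyl ether, aryl silyl ethers being far more acid-stable; any isochroman formed by capture of the cation by the chain oxygen should re-ionise and be funnelled to the same product.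

Step 12
Reactants: 18 2-[3-bromo-2-[2,3-dibromo-4,5-bis(TBSO)benzyl]-4,5-bis(TBSO)phenyl]ethanol
Product: 19 sodium 2-[3-bromo-2-[2,3-dibromo-4,5-bis(TBSO)benzyl]-4,5-bis(TBSO)phenyl]ethyl sulfate
Conditions: SO3·pyridine (3 equiv), pyridine, rt; aq. NaHCO3
Reagents that add atoms: sulfur trioxide pyridine complex, O=S(=O)=O.c1ccncc1; sodium hydrogen carbonate, [Na+].OC([O-])=O
Why: O-Sulfation of the only free hydroxyl with the sulfur trioxide–amine complex needs no selectivity because every phenol is silylated, and the lipophilic sodium salt can be purified on silica.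

Step 13
Reactants: 19 sodium 2-[3-bromo-2-[2,3-dibromo-4,5-bis(TBSO)benzyl]-4,5-bis(TBSO)phenyl]ethyl sulfate
Product: 21 2-[3-bromo-2-(2,3-dibromo-4,5-dihydroxybenzyl)-4,5-dihydroxyphenyl]ethyl hydrogen sulfate (target), via sodium sulfate salt 20 (not isolated)
Conditions: KHF2 (6 equiv), degassed MeOH, rt; then 1 M HCl to pH 2, C18 reversed-phase chromatography (H2O–MeOH), lyophilise
Reagents that add atoms: none
Why: Fluoride-mediated cleavage of the four aryl silyl ethers under mildly acidic conditions should protect the catechols from oxidation and leave the alkyl sulfate monoester untouched, and protonation of the salt then gives the free hydrogen sulfate.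

Compound list
1 | 5-bromovanillin (3-bromo-4-hydroxy-5-methoxybenzaldehyde) | COc1cc(C=O)cc(Br)c1O | starting material
2 | 2,3-dibromo-4-hydroxy-5-methoxybenzaldehyde | COc1cc(C=O)c(Br)c(Br)c1O | intermediate
3 | 2,3-dibromo-4,5-dihydroxybenzaldehyde | O=Cc1cc(O)c(O)c(Br)c1Br | intermediate
4 | 2,3-dibromo-4,5-bis(TBSO)benzaldehyde | O=Cc1cc(O[Si](C)(C)C(C)(C)C)c(O[Si](C)(C)C(C)(C)C)c(Br)c1Br | intermediate
5 | tert-butyl(but-3-yn-1-yloxy)dimethylsilane (TBS ether of 3-butyn-1-ol) | C#CCCO[Si](C)(C)C(C)(C)C | starting material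
6 | [4-(TBSO)but-1-yn-1-yl]lithium | [Li]C#CCCO[Si](C)(C)C(C)(C)C | intermediate (not isolated)
7 | 1-[2,3-dibromo-4,5-bis(TBSO)phenyl]-5-(TBSO)pent-2-yn-1-ol, racemic | OC(C#CCCO[Si](C)(C)C(C)(C)C)c1cc(O[Si](C)(C)C(C)(C)C)c(O[Si](C)(C)C(C)(C)C)c(Br)c1Br | intermediate
8 | 1-[2,3-dibromo-4,5-bis(TBSO)phenyl]-5-(TBSO)pent-2-yn-1-one | O=C(C#CCCO[Si](C)(C)C(C)(C)C)c1cc(O[Si](C)(C)C(C)(C)C)c(O[Si](C)(C)C(C)(C)C)c(Br)c1Br | intermediate
9 | cyclohexane-1,2-dione | O=C1CCCCC1=O | starting material
10 | 3-bromo-2-hydroxycyclohex-2-en-1-one | O=C1CCCC(Br)=C1O | intermediate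
11 | 3-bromo-2-(TBSO)cyclohex-2-en-1-one | O=C1CCCC(Br)=C1O[Si](C)(C)C(C)(C)C | intermediate
12 | lithium 5-bromo-6-(TBSO)cyclohexa-1,5-dien-1-olate | [Li]OC1=CCCC(Br)=C1O[Si](C)(C)C(C)(C)C | intermediate (not isolated)
13 | 1-bromo-2,3-bis(TBSO)cyclohexa-1,3-diene | BrC1=C(O[Si](C)(C)C(C)(C)C)C(O[Si](C)(C)C(C)(C)C)=CCC1 | intermediate
14 | [(1RS,4RS)-1-bromo-3-[2-(TBSO)ethyl]-5,6-bis(TBSO)bicyclo[2.2.2]octa-2,5-dien-2-yl][2,3-dibromo-4,5-bis(TBSO)phenyl]methanone, racemic, the (1S,4S) enantiomer drawn | Br[C@]12CC[C@H](C(O[Si](C)(C)C(C)(C)C)=C1O[Si](C)(C)C(C)(C)C)C(CCO[Si](C)(C)C(C)(C)C)=C2C(=O)c3cc(O[Si](C)(C)C(C)(C)C)c(O[Si](C)(C)C(C)(C)C)c(Br)c3Br | intermediate (not isolated)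
15 | [2-bromo-6-[2-(TBSO)ethyl]-3,4-bis(TBSO)phenyl][2,3-dibromo-4,5-bis(TBSO)phenyl]methanone | CC(C)(C)[Si](C)(C)OCCc1cc(O[Si](C)(C)C(C)(C)C)c(O[Si](C)(C)C(C)(C)C)c(Br)c1C(=O)c1cc(O[Si](C)(C)C(C)(C)C)c(O[Si](C)(C)C(C)(C)C)c(Br)c1Br | intermediate
16 | [2-bromo-6-[2-(TBSO)ethyl]-3,4-bis(TBSO)phenyl][2,3-dibromo-4,5-bis(TBSO)phenyl]methanol, racemic | CC(C)(C)[Si](C)(C)OCCc1cc(O[Si](C)(C)C(C)(C)C)c(O[Si](C)(C)C(C)(C)C)c(Br)c1C(O)c1cc(O[Si](C)(C)C(C)(C)C)c(O[Si](C)(C)C(C)(C)C)c(Br)c1Br | intermediate
17 | tert-butyl[2-[3-bromo-2-[2,3-dibromo-4,5-bis(TBSO)benzyl]-4,5-bis(TBSO)phenyl]ethoxy]dimethylsilane | CC(C)(C)[Si](C)(C)OCCc1cc(O[Si](C)(C)C(C)(C)C)c(O[Si](C)(C)C(C)(C)C)c(Br)c1Cc1cc(O[Si](C)(C)C(C)(C)C)c(O[Si](C)(C)C(C)(C)C)c(Br)c1Br | intermediate (not isolated)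
18 | 2-[3-bromo-2-[2,3-dibromo-4,5-bis(TBSO)benzyl]-4,5-bis(TBSO)phenyl]ethanol | OCCc1cc(O[Si](C)(C)C(C)(C)C)c(O[Si](C)(C)C(C)(C)C)c(Br)c1Cc1cc(O[Si](C)(C)C(C)(C)C)c(O[Si](C)(C)C(C)(C)C)c(Br)c1Br | intermediate
19 | sodium 2-[3-bromo-2-[2,3-dibromo-4,5-bis(TBSO)benzyl]-4,5-bis(TBSO)phenyl]ethyl sulfate | [Na+].[O-]S(=O)(=O)OCCc1cc(O[Si](C)(C)C(C)(C)C)c(O[Si](C)(C)C(C)(C)C)c(Br)c1Cc1cc(O[Si](C)(C)C(C)(C)C)c(O[Si](C)(C)C(C)(C)C)c(Br)c1Br | intermediate
20 | sodium 2-[3-bromo-2-(2,3-dibromo-4,5-dihydroxybenzyl)-4,5-dihydroxyphenyl]ethyl sulfate | [Na+].[O-]S(=O)(=O)OCCc1cc(O)c(O)c(Br)c1Cc1cc(O)c(O)c(Br)c1Br | intermediate (not isolated)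
21 | 2-[3-bromo-2-(2,3-dibromo-4,5-dihydroxybenzyl)-4,5-dihydroxyphenyl]ethyl hydrogen sulfate (CNP0136879.0) | O=S(=O)(O)OCCc1cc(O)c(O)c(Br)c1Cc1cc(O)c(O)c(Br)c1Br | target

Total step count: 13 steps.
Longest linear sequence: 10 steps (steps 1, 2, 3, 4, 5, 9, 10, 11, 12, 13, from 1). The diene branch (steps 6–8) joins at step 9.

Steps most likely to fail

1. Step 9. Bond formation at the fully substituted, bromine-bearing diene terminus may be slow enough that diene 1,5-hydrogen shifts, enol ether cleavage or ynone polymerisation win, or the addition may occur in the reversed orientation. The fallback replaces the cycloaddition by a Friedel–Crafts benzylation; it sets out from 1 and 2 and comes back at 17. Compound 1 is O-methylated (MeI, K2CO3, DMF) to 3-bromo-4,5-dimethoxybenzaldehyde F1, methylenated (Ph3PCH3Br, KOtBu, THF) to 1-bromo-5-ethenyl-2,3-dimethoxybenzene F2, hydroborated and oxidised (9-BBN, THF; H2O2, NaOH) to 2-(3-bromo-4,5-dimethoxyphenyl)ethanol F3 and acetylated (Ac2O, pyridine) to 2-(3-bromo-4,5-dimethoxyphenyl)ethyl acetate F4. Compound 2 is O-methylated in the same way to 2,3-dibromo-4,5-dimethoxybenzaldehyde F5 and reduced (NaBH4, MeOH) to (2,3-dibromo-4,5-dimethoxyphenyl)methanol F6. F6 and F4 with AlCl3 in CH2Cl2 at 0 °C should give, by attack para to a methoxy group between the bromine and the side chain, 2-[3-bromo-2-(2,3-dibromo-4,5-dimethoxybenzyl)-4,5-dimethoxyphenyl]ethyl acetate F7. BBr3 in CH2Cl2 with a methanol quench should remove the four methyl groups and the acetate to give 3-bromo-4-(2,3-dibromo-4,5-dihydroxybenzyl)-5-(2-hydroxyethyl)benzene-1,2-diol F8. Silylation of all five hydroxyl groups (TBSCl, imidazole, DMF) returns to the route at 17, which is isolated here and taken to 18 by the aqueous acid stage of step 11.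

2. Step 8. Enolisation may occur on the wrong side (γ-deprotonation next to the bromoalkene), the amide may attack the β-bromo enone, or the dienol ether may hydrolyse during isolation. The fallback installs the bromine after the first enol ether instead of before; it sets out from 9 and comes back at 13. Double soft enolisation of 9 (TBSOTf, Et3N, CH2Cl2, 0 °C) gives 2,3-bis(TBSO)cyclohexa-1,3-diene F9. One equivalent of NBS in THF at −78 °C brominates one enol ether terminus to give racemic 6-bromo-2-(TBSO)cyclohex-2-en-1-one F10. Renewed soft enolisation (TBSOTf, Et3N, CH2Cl2, 0 °C) toward the more acidic bromine-bearing α-carbon gives 13.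

3. Step 11. The diarylmethyl cation may be captured by the side-chain oxygen (isochroman formation) faster than by the silane, or acid may strip aryl silyl ethers. The fallback removes the hydroxyl by activation and hydride displacement without strong acid; it sets out from 16 and comes back at 18. MsCl and Et3N in CH2Cl2 at 0 °C should convert 16, through the labile mesylate and the chloride released with it, into racemic [2-bromo-6-[2-(TBSO)ethyl]-3,4-bis(TBSO)phenyl][2,3-dibromo-4,5-bis(TBSO)phenyl]chloromethane F11. NaBH4 in DMSO at rt reduces this doubly benzylic chloride to 17, which is isolated, and PPTS in MeOH at rt cleaves only the primary alkyl silyl ether to give 18.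

Further compounds
F1 | step 9 | 3-bromo-4,5-dimethoxybenzaldehyde | COc1cc(C=O)cc(Br)c1OC
F2 | step 9 | 1-bromo-5-ethenyl-2,3-dimethoxybenzene | COc1cc(C=C)cc(Br)c1OC
F3 | step 9 | 2-(3-bromo-4,5-dimethoxyphenyl)ethanol | COc1cc(CCO)cc(Br)c1OC
F4 | step 9 | 2-(3-bromo-4,5-dimethoxyphenyl)ethyl acetate | COc1cc(CCOC(C)=O)cc(Br)c1OC
F5 | step 9 | 2,3-dibromo-4,5-dimethoxybenzaldehyde | COc1cc(C=O)c(Br)c(Br)c1OC
F6 | step 9 | (2,3-dibromo-4,5-dimethoxyphenyl)methanol | COc1cc(CO)c(Br)c(Br)c1OC
F7 | step 9 | 2-[3-bromo-2-(2,3-dibromo-4,5-dimethoxybenzyl)-4,5-dimethoxyphenyl]ethyl acetate | CC(=O)OCCc1cc(OC)c(OC)c(Br)c1Cc1cc(OC)c(OC)c(Br)c1Br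
F8 | step 9 | 3-bromo-4-(2,3-dibromo-4,5-dihydroxybenzyl)-5-(2-hydroxyethyl)benzene-1,2-diol | OCCc1cc(O)c(O)c(Br)c1Cc1cc(O)c(O)c(Br)c1Br
F9 | step 8 | 2,3-bis(TBSO)cyclohexa-1,3-diene | CC(C)(C)[Si](C)(C)OC1=CCCC=C1O[Si](C)(C)C(C)(C)C
F10 | step 8 | 6-bromo-2-(TBSO)cyclohex-2-en-1-one, racemic | O=C1C(Br)CCC=C1O[Si](C)(C)C(C)(C)C
F11 | step 11 | [2-bromo-6-[2-(TBSO)ethyl]-3,4-bis(TBSO)phenyl][2,3-dibromo-4,5-bis(TBSO)phenyl]chloromethane, racemic | ClC(c1c(Br)c(O[Si](C)(C)C(C)(C)C)c(O[Si](C)(C)C(C)(C)C)cc1CCO[Si](C)(C)C(C)(C)C)c1cc(O[Si](C)(C)C(C)(C)C)c(O[Si](C)(C)C(C)(C)C)c(Br)c1Br
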